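The data were generated by integration from invented constants, and the scatter is random.

The share of Tgt at 15 min cannot be read off the earlier runs, because their last readings stand earlier, at 8.00 min. A rule has to carry them forward before one flask is chosen for charging first.

| setting | blue | ochre | green | winter | summer | autumn | dusk | dawn | spring |
|---|---|---|---|---|---|---|---|---|---|
| Sub | 0.37 M | 2.7 M | 1.5 M | 0.50 M | 3.0 M | 1.0 M | 1.5 M | 1.5 M | 1.5 M |
| Rgt | 1.5 M | 1.5 M | 1.2 M | 1.50 M | 1.00 M | 3.00 M | 1.50 M | 0.400 M | 2.50 M |
| remark | run made earlier | run made earlier | run made earlier |  |  |  |  |  |  |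
| time |  |  |  | 15 min | 15 min | 15 min | 15 min | 15 min | 15 min |

- blue (time / min: Tgt / %, Ofp / %): 1.00: 16.7, 0; 2.00: 27.6, 0.7; 3.00: 36.9, 0.4; 4.00: 42.4, 2.4; 5.00: 47.5, 2.4; 6.00: 50.9, 4.1; 8.00: 52.3, 7.4
- ochre (time / min: Tgt / %, Ofp / %): 1.00: 12.5, 0.9; 2.00: 20.6, 1.3; 3.00: 23.4, 2.0; 4.00: 25.3, 3.6; 5.00: 25.7, 5.3; 6.00: 26.1, 6.5; 8.00: 23.6, 8.6
- green (time / min: Tgt / %, Ofp / %): 0.667: 8.6, 0; 2.00: 19.6, 0.8; 4.00: 26.6, 2.0; 5.00: 27.6, 3.6; 8.00: 28.3, 7.6

(readings scatter by 0.5 percentage points)

- a reading or a percentage of Tgt counts all its forms, free or not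

* the flasks put in order of share of Tgt in all that became Tgt or Ofp, best first, at 15 min (winter / summer / autumn / dusk / dawn / spring)
* the share of Tgt in all that became Tgt or Ofp of the flask you put first, at 15 min
* the share of Tgt in all that became Tgt or Ofp of the flask you put last, at 15 min

At the last reading, the ratio of Ofp to Tgt is 0.141 in blue, with 0.194 M of Tgt, and 0.364 in ochre, with 0.637 M. It is higher in ochre, though both were charged with 1.5 M of Rgt. The reading to carry is therefore the wear coefficient, the ratio of Ofp to Tgt divided by the molar Tgt and by the time: green reads 0.0791 /M/min, blue 0.0914 /M/min, ochre 0.0715 /M/min. The share (the selectivity) is then, with Tgt held steady over the time, one divided by one plus coefficient times Tgt times time.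

Tgt in a new flask is estimated from green, where the readings have nearly stopped rising (27.6%, then 28.3%). Assuming a partner formed with each Tgt, Tgt squared over the remaining Sub and Rgt reads 0.283. That quotient gives dawn 0.239 M of Tgt and spring 0.661 M. The reckoned shares at 15 min are 77.9% for dawn and 56.0% for spring, so dawn is charged first and spring is left.

The forecast gives autumn > spring > winter > dusk > summer > dawn, with 81% at the top and 45% at the bottom, and holds as an uncertain suggestion that “free Rgt protects Tgt”. It puts dawn last, where this reckoning puts it ahead of spring.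

The flasks give dawn > winter > summer > dusk > autumn > spring, from 79.9% down to 49.8%.

    Sub + Rgt ⇌ Tgt + Byp (K = 0.330, k = 0.00200 /M/s)
    Sub + Tgt ⇌ Imd, settled at all times (K = 0.470 /M)
    Tgt + Byp → Ofp (k = 0.00250 /M/s)

In dawn at 15 min, the first step relaxes with a half-life of 2.42 min, shorter than the 20 min half-life of free Tgt on its way to Ofp. With dawn's Tgt of 15.2% at that time, the coefficient gives 78.7% beside the 79.9% of the flask. Dawn left until 25 min, with the reckoned Tgt unchanged, should give 67.9%; the computed share there is 66.5%, with Tgt at 13.7%.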